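**Retrosynthetic overview**
1. Last step removes two MOM ethers; before that, the 2H‑pyran is fused onto a dibenzo[b,f]oxepin‑10(11H)‑one with prenal (Knoevenagel condensation, then oxa‑6π electrocyclisation).
2. The oxepinone comes from intramolecular Pd ketone α‑arylation (C11–aryl bond), after an SNAr diaryl‑ether union of two arene halves of similar size (A‑ring prenylated bromophenol + B‑ring 2‑fluoroacetophenone).
3. A‑ring half from resorcinol (dibromination, mono‑MOM, chemoselective Br/Li exchange → Cu → prenylation); B‑ring half from 3‑fluorophenol (MOM, para‑bromination, Br/Li → Weinreb acylation).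
4. Both C5 units (prenyl bromide for the side chain, prenal for the pyran) are made from prenol.
5. Ring order: both benzene rings are bought; oxepine formed in step 10; pyran formed in step 11.

Assumption: the target has no stereocentre and no stereogenic double bond (it is achiral), so "single enantiomer" needs no stereocontrol; the structure is made exactly as drawn.

---

**Step 1**
Reactants: 1, resorcinol
Product: 2, 4,6‑dibromobenzene‑1,3‑diol
Conditions: Br2 (2.0 equiv), CHCl3, 0 °C → rt
Reagents that add atoms: bromine, BrBr
Why: Electrophilic aromatic bromination; C4 and C6 are each ortho to one OH and para to the other, whereas C2 is flanked by both, so two equivalents in a non‑aqueous solvent stop at the 4,6‑dibromide.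

**Step 2**
Reactants: 2, 4,6‑dibromobenzene‑1,3‑diol
Product: 3, 2,4‑dibromo‑5‑(methoxymethoxy)phenol
Conditions: NaH (1.0 equiv), THF/DMF, 0 °C; MOMCl (1.0 equiv); chromatography, recovered 2 recycled
Reagents that add atoms: chloromethyl methyl ether, COCCl
Why: Williamson‑type O‑alkylation of the mono‑phenoxide; because 2 is symmetric, any mono‑alkylation gives the same single product (roughly statistical yield).

**Step 3**
Reactants: 4, 3‑methylbut‑2‑en‑1‑ol (prenol)
Product: 5, 1‑bromo‑3‑methylbut‑2‑ene (prenyl bromide)
Conditions: PBr3 (0.4 equiv), Et2O, −10 → 0 °C; used fresh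
Reagents that add atoms: phosphorus tribromide, BrP(Br)Br
Why: SN2 bromination of the primary allylic alcohol via its phosphite at low temperature gives the primary bromide free of the tertiary isomer and HBr.

**Step 4**
Reactants: 3, 2,4‑dibromo‑5‑(methoxymethoxy)phenol; 5, prenyl bromide
Product: 6, 2‑bromo‑5‑(methoxymethoxy)‑4‑(3‑methylbut‑2‑en‑1‑yl)phenol
Conditions: n‑BuLi (2.2 equiv), THF, −78 °C; CuBr·SMe2 (1.1 equiv), −78 → −40 °C; 5 (1.5 equiv), → 0 °C; aq NH4Cl
Reagents that add atoms: none (the C5 unit comes from 5)
Why: After OH deprotonation, Br/Li exchange occurs at the bromide ortho to the chelating OMOM group (the bromide ortho to ArOLi exchanges far more slowly at −78 °C), and the arylcopper is allylated at the primary carbon (SN2) because γ‑attack would create a quaternary centre.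

**Step 5**
Reactants: 7, 3‑fluorophenol
Product: 8, 1‑fluoro‑3‑(methoxymethoxy)benzene
Conditions: MOMCl (1.2 equiv), i‑Pr2NEt, CH2Cl2, 0 °C → rt
Reagents that add atoms: chloromethyl methyl ether, COCCl
Why: Standard phenol O‑alkylation to an acetal ether that survives organolithium, SNAr and Pd/base conditions.

**Step 6**
Reactants: 8, 1‑fluoro‑3‑(methoxymethoxy)benzene
Product: 9, 1‑bromo‑2‑fluoro‑4‑(methoxymethoxy)benzene
Conditions: NBS (1.05 equiv), MeCN, 0 °C → rt
Reagents that add atoms: N‑bromosuccinimide, O=C1CCC(=O)N1Br
Why: Electrophilic bromination under neutral conditions goes para to the strongest donor (OMOM), a position also ortho to F.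

**Step 7**
Reactants: 9, 1‑bromo‑2‑fluoro‑4‑(methoxymethoxy)benzene; 10, N‑methoxy‑N‑methylacetamide
Product: 11, 1‑[2‑fluoro‑4‑(methoxymethoxy)phenyl]ethan‑1‑one
Conditions: n‑BuLi (1.05 equiv), THF, −78 °C, 20 min; 10 (1.2 equiv), −78 → 0 °C; aq NH4Cl
Reagents that add atoms: none (acetyl comes from 10)
Why: Br/Li exchange followed by Weinreb ketone synthesis (the chelated tetrahedral intermediate prevents over‑addition); −78 °C keeps the ortho‑fluoroaryllithium from losing LiF to a benzyne.

**Step 8**
Reactants: 4, prenol
Product: 12, 3‑methylbut‑2‑enal (prenal)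
Conditions: activated MnO2 (10 equiv), CH2Cl2, rt; filter, careful concentration
Reagents that add atoms: none
Why: Chemoselective oxidation of an allylic alcohol gives acid‑free aldehyde, which matters for the amine‑catalysed condensation in step 11.

**Step 9**
Reactants: 6, 2‑bromo‑5‑(methoxymethoxy)‑4‑prenylphenol; 11, 1‑[2‑fluoro‑4‑(methoxymethoxy)phenyl]ethan‑1‑one
Product: 13, 1‑{2‑[2‑bromo‑5‑(methoxymethoxy)‑4‑(3‑methylbut‑2‑en‑1‑yl)phenoxy]‑4‑(methoxymethoxy)phenyl}ethan‑1‑one
Conditions: Cs2CO3 (1.5 equiv), DMSO, 90 °C
Reagents that add atoms: none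
Why: SNAr of the phenoxide on the fluoride ortho to the acetyl group (Meisenheimer complex stabilised by the carbonyl); the electron‑rich aryl bromide, MOM ethers and prenyl group are inert.

**Step 10**
Reactants: 13, the diaryl ether bromo‑ketone
Product: 14, 3,7‑bis(methoxymethoxy)‑2‑(3‑methylbut‑2‑en‑1‑yl)dibenzo[b,f]oxepin‑10(11H)‑one (C=O on the B‑ring side, CH2 on the A‑ring side)
Conditions: Pd2(dba)3 (2.5 mol %), XPhos (6 mol %), NaOt‑Bu (2.2 equiv), degassed toluene (0.02 M), 80 °C
Reagents that add atoms: none
Why: Intramolecular Pd‑catalysed ketone α‑arylation (Buchwald–Hartwig type): Pd(0) inserts into the only C–Br bond and the methyl‑ketone enolate (the only enolisable site) closes the seven‑membered ring, with high dilution suppressing intermolecular arylation.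

**Step 11**
Reactants: 14, the oxepinone; 12, prenal
Product: 15, bis(methoxymethyl) ether of the target (2,2‑dimethyl‑2H‑pyran fused across C10=C11, pyran O on the carbon bearing the B ring)
Conditions: 12 (3 equiv), ethylenediammonium diacetate (20 mol %), 4 Å MS, toluene, 90 °C
Reagents that add atoms: none (the C5 unit comes from 12)
Why: Knoevenagel‑type condensation of the C11 methylene (α to C=O and benzylic) with the enal iminium at its carbonyl carbon (the β‑carbon is disubstituted, disfavouring 1,4‑addition) gives the 1‑oxatriene, which closes by oxa‑6π electrocyclisation to the 2H‑pyran (formal [3+3] annulation).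

**Step 12**
Reactants: 15, bis(MOM) ether of the target
Product: 16, target
Conditions: TMSOTf (4 equiv), 2,2′‑bipyridyl (6 equiv), MeCN, 0 °C → rt; then H2O
Reagents that add atoms: none
Why: Bipyridyl‑buffered silyl triflate converts ArOMOM to ArOTMS, hydrolysed on work‑up, so both acetals are cleaved without Brønsted acid that could cyclise the ortho‑prenyl phenol or open the dienol‑ether pyran.

---

**Compound list**
1 | resorcinol | Oc1cccc(O)c1 | starting material
2 | 4,6‑dibromobenzene‑1,3‑diol | Oc1cc(O)c(Br)cc1Br | intermediate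
3 | 2,4‑dibromo‑5‑(methoxymethoxy)phenol | COCOc1cc(O)c(Br)cc1Br | intermediate
4 | 3‑methylbut‑2‑en‑1‑ol (prenol) | CC(C)=CCO | starting material
5 | 1‑bromo‑3‑methylbut‑2‑ene | CC(C)=CCBr | intermediate
6 | 2‑bromo‑5‑(methoxymethoxy)‑4‑(3‑methylbut‑2‑en‑1‑yl)phenol | COCOc1cc(O)c(Br)cc1CC=C(C)C | intermediate
7 | 3‑fluorophenol | Oc1cccc(F)c1 | starting material
8 | 1‑fluoro‑3‑(methoxymethoxy)benzene | COCOc1cccc(F)c1 | intermediate
9 | 1‑bromo‑2‑fluoro‑4‑(methoxymethoxy)benzene | COCOc1ccc(Br)c(F)c1 | intermediate
10 | N‑methoxy‑N‑methylacetamide | CC(=O)N(C)OC | starting material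
11 | 1‑[2‑fluoro‑4‑(methoxymethoxy)phenyl]ethan‑1‑one | CC(=O)c1ccc(OCOC)cc1F | intermediate
12 | 3‑methylbut‑2‑enal | CC(C)=CC=O | intermediate
13 | 1‑{2‑[2‑bromo‑5‑(methoxymethoxy)‑4‑prenylphenoxy]‑4‑(methoxymethoxy)phenyl}ethan‑1‑one | CC(=O)c1ccc(OCOC)cc1Oc1cc(OCOC)c(CC=C(C)C)cc1Br | intermediate
14 | 3,7‑bis(methoxymethoxy)‑2‑prenyldibenzo[b,f]oxepin‑10(11H)‑one | O=C1Cc2cc(CC=C(C)C)c(OCOC)cc2Oc2cc(OCOC)ccc21 | intermediate
15 | bis(MOM) ether of the target | CC(C)=CCc1cc2c(cc1OCOC)Oc1cc(OCOC)ccc1C1=C2C=CC(C)(C)O1 | intermediate
16 | target | CC(C)=CCc1cc2c(cc1O)Oc1cc(O)ccc1C1=C2C=CC(C)(C)O1 | target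

**Totals**
Total steps: 12.
Longest linear sequence: 7 steps (1 → 2 → 4 → 9 → 10 → 11 → 12 from resorcinol; the 3‑fluorophenol arm, 5 → 6 → 7 → 9 → 10 → 11 → 12, is equally long).

**Three steps most likely to fail, with fallbacks**
- **Step 11 (pyran annulation on a ketone that is not a 1,3‑dicarbonyl).** Fallback: build the pyran at a higher oxidation level. C‑acylate the enolate of 14 with 3‑methylbut‑2‑enoyl chloride, let the enolised 1,3‑diketone close by 6‑endo oxa‑Michael addition to the 2,2‑dimethyl‑2,3‑dihydropyran‑4‑one, then Luche reduction and dehydration to the 2H‑pyran.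
- **Step 10 (seven‑membered ring by Pd α‑arylation; competing intermolecular arylation or debromination).** Fallback: close the ring by the classical route instead. Ullmann‑couple an A‑ring (2‑hydroxyaryl)acetic ester with a B‑ring 3‑alkoxy‑bromobenzene, hydrolyse, and cyclise by intramolecular Friedel–Crafts acylation para to the B‑ring oxygen. The prenyl group would then go on afterwards from an A‑ring bromide (Br/Cu or Stille), since it would not survive the acid.
- **Step 12 (MOM removal next to an ortho‑prenyl phenol and a dienol‑ether pyran).** Fallback: change the protecting‑group plan to a fluoride‑labile one. Either carry both phenols as SEM ethers from steps 2 and 5 and finish with TBAF/DMPU, or swap MOM for TBS at ketone 14 (HCl/MeOH, then TBSCl) before annulation and finish with TBAF.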